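**Retrosynthetic overview**

- Numbering (furo[3,4-c]furan): C1(Ar)–O2–C3H2–C3a(OH)–C4(Ar)–O5–C6H2–C6a(H); ring A = C1, O2, C3, C3a, C6a; ring B = C3a, C4, O5, C6, C6a; H-1, HO-3a, H-4 and H-6a all lie on one face, so both aryl groups are endo.
- Removing OH from C3a and H from C6a leaves a C3a=C6a alkene with a twofold axis through the middle of that bond; the axis maps ring A onto ring B and keeps both aryl groups on one face, so syn hydration anti to the aryl groups gives the target whichever carbon takes the OH.
- Key disconnection: both O–CH2 bonds (O2–C3 and O5–C6) of that alkene, back to the acyclic (1S,4S)-2,3-dimethylidenebutane-1,4-diol 8. The enabling feature is that C3, C3a, C6a and C6 are the four carbons of a buta-1,3-diene whose CH2 ends each stand 1,5 to one carbinol oxygen (O2–C1–C6a–C3a–C3 and O5–C4–C3a–C6a–C6); an iodine-mediated oxidative 1,4-double cycloetherification closes ring A, then ring B, at CH2 carbons only, so the kinetically set endo benzylic centres are never exposed to equilibration.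
- Diene 8 comes from the (S,S)-ynediol 6 by ethylene–alkyne cross-metathesis; 6 comes from acetylene and two molecules of O-benzylvanillin by bis-Grignard addition, oxidation and double CBS reduction.
- Order of ring formation: ring A, then ring B (both in step 5); then C3a–OH and C6a–H by hydroboration–oxidation; debenzylation last.

Key step: step 5

Assumption: in the CBS reduction (step 3) the aryl group is taken as the larger ketone substituent and the alkynyl group as the smaller one; if the opposite sense of induction were found, the enantiomeric catalyst would be used.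

**Route**

Step 1
Reactants: 1 4-(benzyloxy)-3-methoxybenzaldehyde (2 equiv); 2 acetylene
Product: 4 1,4-bis[4-(benzyloxy)-3-methoxyphenyl]but-2-yne-1,4-diol (like/meso mixture), via acetylenebis(magnesium bromide) 3 (not isolated)
Conditions: EtMgBr (2.1 equiv), acetylene, THF, 0 °C to 40 °C; then 1, 0 °C to rt; aq NH4Cl
Reagents that add atoms: none
Why: Double deprotonation of acetylene gives the bis-Grignard reagent 3, which adds to two molecules of 1 (alkynyl Grignard 1,2-addition); the configuration of the carbinols is irrelevant because both are oxidized in step 2.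

Step 2
Reactants: 4 1,4-bis[4-(benzyloxy)-3-methoxyphenyl]but-2-yne-1,4-diol
Product: 5 1,4-bis[4-(benzyloxy)-3-methoxyphenyl]but-2-yne-1,4-dione
Conditions: activated MnO2 (excess), CH2Cl2, rt
Reagents that add atoms: none
Why: MnO2 oxidation of doubly activated (benzylic and propargylic) alcohols should proceed under neutral conditions and converges both diastereomers of 4 on one achiral ynedione.

Step 3
Reactants: 5 1,4-bis[4-(benzyloxy)-3-methoxyphenyl]but-2-yne-1,4-dione
Product: 6 (1S,4S)-1,4-bis[4-(benzyloxy)-3-methoxyphenyl]but-2-yne-1,4-diol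
Conditions: (S)-2-methyl-CBS-oxazaborolidine (20 mol%), catecholborane (2.5 equiv), CH2Cl2, −78 °C; MeOH, then aq NaOH wash; chromatography to remove the meso diol (returned to step 2)
Reagents that add atoms: none
Why: Corey–Bakshi–Shibata reduction: with aryl as the large and the rod-like alkynyl as the small substituent, the (S)-catalyst should deliver hydride to the same face of both carbonyls and set both carbinol centres as S; a wrong-face event ends mainly in the separable meso diol, so the like diol should be enriched beyond the single-event selectivity (statistical amplification in a twofold reduction).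

Step 4
Reactants: 6 (1S,4S)-1,4-bis[4-(benzyloxy)-3-methoxyphenyl]but-2-yne-1,4-diol; 7 ethylene
Product: 8 (1S,4S)-1,4-bis[4-(benzyloxy)-3-methoxyphenyl]-2,3-dimethylidenebutane-1,4-diol
Conditions: second-generation Grubbs catalyst RuCl2(=CHPh)(H2IMes)(PCy3) (10 mol%), ethylene (4 atm), CH2Cl2, 40 °C
Reagents that add atoms: none
Why: Ethylene–alkyne cross-metathesis (enyne metathesis): the ruthenium methylidene adds to the alkyne and the vinylcarbene is released by ethylene, so each alkyne carbon gains a =CH2 group; free propargylic hydroxyls are tolerated by the N-heterocyclic carbene catalyst and the stereocentres are not touched.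

Step 5
Reactants: 8 (1S,4S)-1,4-bis[4-(benzyloxy)-3-methoxyphenyl]-2,3-dimethylidenebutane-1,4-diol
Product: 10 (1S,4S)-1,4-bis[4-(benzyloxy)-3-methoxyphenyl]-4,6-dihydro-1H,3H-furo[3,4-c]furan, via monocyclic allylic iodide 9 (not isolated)
Conditions: I2 (1.05 equiv), NaHCO3 (3 equiv), dry MeCN, 0 °C to rt, dark
Reagents that add atoms: none
Why: Proposed new method: iodine should add to one terminal CH2 (C6) of the conjugated diene to give an iodomethyl-bearing tertiary allyl cation over C6a–C3a–C3 (in equilibrium with the iodonium ion), whose far CH2 end (C3) is captured by the hydroxyl on C1, and after loss of HI to NaHCO3 the second hydroxyl displaces the primary allylic iodide of 9; the closest known reaction types are the 5-endo iodoetherification of homoallylic alcohols and the 1,4-addition of bromine to 2,3-disubstituted buta-1,3-dienes followed by Williamson closure of a cis-4-halobut-2-en-1-ol. Ring A (O2–C3 bond) closes by attack of oxygen on the CH2 terminus of the allyl cation, a vinylogous 5-endo closure that leaves the new tetrasubstituted C3a=C6a bond inside the ring, and ring B (O5–C6 bond) closes by 5-exo-tet SN2 displacement. No stereocentre is created: both closures take place at CH2 carbons, so the S configuration of C1 and C4 from step 3 is carried through unchanged and the two aryl groups of 10 are necessarily cis. The step needs 1,4- instead of 1,2-addition and five- instead of three- or four-membered ring formation; the first should follow from the fully substituted allyl cation and the tetrasubstituted alkene product under reversible iodonium formation, the second from ring strain, since each hydroxyl can reach only one CH2 through a five-membered transition state. The first ring also locks the alkene geometry, holding the CH2I group and the remaining carbinol cis on the new double bond so that the second closure is assured.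

Step 6
Reactants: 10 (1S,4S)-1,4-bis[4-(benzyloxy)-3-methoxyphenyl]-4,6-dihydro-1H,3H-furo[3,4-c]furan
Product: 12 (1R,3aS,4S,6aR)-1,4-bis[4-(benzyloxy)-3-methoxyphenyl]tetrahydro-1H,3H-furo[3,4-c]furan-3a(4H)-ol, via tertiary alkylborane 11 (not isolated)
Conditions: BH3·THF (3 equiv), THF, 0 °C to rt; then aq NaOH, H2O2, 0 °C to rt
Reagents that add atoms: hydrogen peroxide, OO
Why: Hydroboration–oxidation: borane should add syn to the C3a=C6a bond on the face opposite both aryl groups and oxidation proceeds with retention, which sets C3a (OH) and C6a (H) cis to each other and trans to the aryl groups (substrate control), while the twofold axis of 10 makes both regiochemical modes give the same product.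

Step 7
Reactants: 12 (1R,3aS,4S,6aR)-1,4-bis[4-(benzyloxy)-3-methoxyphenyl]tetrahydro-1H,3H-furo[3,4-c]furan-3a(4H)-ol
Product: 13 (1R,3aS,4S,6aR)-1,4-bis(4-hydroxy-3-methoxyphenyl)tetrahydro-1H,3H-furo[3,4-c]furan-3a(4H)-ol (target)
Conditions: H2 (1 atm), Pd/C (palladium on carbon, 10 wt%), EtOAc, rt, stopped at full conversion
Reagents that add atoms: none
Why: Hydrogenolysis of the two aryl benzyl ethers under neutral conditions, chosen because the endo-aryl benzylic centres would epimerize under acid; aryl benzyl ethers should be cleaved faster than the ring benzylic C–O bonds.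

**Compound list**

1 | 4-(benzyloxy)-3-methoxybenzaldehyde (O-benzylvanillin) | O=Cc1ccc(OCc2ccccc2)c(OC)c1 | starting material
2 | acetylene | C#C | starting material
3 | acetylenebis(magnesium bromide) | Br[Mg]C#C[Mg]Br | intermediate
4 | 1,4-bis[4-(benzyloxy)-3-methoxyphenyl]but-2-yne-1,4-diol, like/meso mixture | OC(C#CC(O)c1ccc(OCc2ccccc2)c(OC)c1)c1ccc(OCc2ccccc2)c(OC)c1 | intermediate
5 | 1,4-bis[4-(benzyloxy)-3-methoxyphenyl]but-2-yne-1,4-dione | O=C(C#CC(=O)c1ccc(OCc2ccccc2)c(OC)c1)c1ccc(OCc2ccccc2)c(OC)c1 | intermediate
6 | (1S,4S)-1,4-bis[4-(benzyloxy)-3-methoxyphenyl]but-2-yne-1,4-diol | O[C@H](C#C[C@@H](O)c1ccc(OCc2ccccc2)c(OC)c1)c1ccc(OCc2ccccc2)c(OC)c1 | intermediate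
7 | ethylene | C=C | starting material
8 | (1S,4S)-1,4-bis[4-(benzyloxy)-3-methoxyphenyl]-2,3-dimethylidenebutane-1,4-diol | O[C@H](C(=C)C(=C)[C@@H](O)c1ccc(OCc2ccccc2)c(OC)c1)c1ccc(OCc2ccccc2)c(OC)c1 | intermediate
9 | (S)-[4-(benzyloxy)-3-methoxyphenyl]{(5S)-5-[4-(benzyloxy)-3-methoxyphenyl]-4-(iodomethyl)-2,5-dihydrofuran-3-yl}methanol | ICC1=C([C@@H](O)c2ccc(OCc3ccccc3)c(OC)c2)CO[C@H]1c1ccc(OCc2ccccc2)c(OC)c1 | intermediate
10 | (1S,4S)-1,4-bis[4-(benzyloxy)-3-methoxyphenyl]-4,6-dihydro-1H,3H-furo[3,4-c]furan (C3a=C6a alkene, aryl groups cis, twofold-symmetric) | COc1cc([C@@H]2OCC3=C2CO[C@H]3c2ccc(OCc4ccccc4)c(OC)c2)ccc1OCc1ccccc1 | intermediate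
11 | cis-fused 3a-boranyl-1,4-bis[4-(benzyloxy)-3-methoxyphenyl]tetrahydro-1H,3H-furo[3,4-c]furan (BH2 and H-6a on the face opposite the aryl groups) | COc1cc([C@@H]2OC[C@@]3(B)[C@@H]2CO[C@H]3c2ccc(OCc4ccccc4)c(OC)c2)ccc1OCc1ccccc1 | intermediate
12 | (1R,3aS,4S,6aR)-1,4-bis[4-(benzyloxy)-3-methoxyphenyl]tetrahydro-1H,3H-furo[3,4-c]furan-3a(4H)-ol | COc1cc([C@@H]2OC[C@@]3(O)[C@@H]2CO[C@H]3c2ccc(OCc4ccccc4)c(OC)c2)ccc1OCc1ccccc1 | intermediate
13 | (1R,3aS,4S,6aR)-1,4-bis(4-hydroxy-3-methoxyphenyl)tetrahydro-1H,3H-furo[3,4-c]furan-3a(4H)-ol (both aryl groups endo; H-1, HO-3a, H-4, H-6a on one face) | COc1cc([C@@H]2OC[C@@]3(O)[C@@H]2CO[C@H]3c2ccc(O)c(OC)c2)ccc1O | target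

**Step count and risks**

Total step count: 7. Longest linear sequence: 7 steps (from 1).

Steps most likely to fail:

1. Step 5 (proposed new method). The risks are 1,2-addition with three- or four-membered ring closure competing with the 1,4-mode, ionization of the electron-rich benzylic carbinols by HI, and further reaction of the product alkene with iodine. The fallback, a stepwise version of the same disconnection, sets out from 8 and comes back at 10. Both hydroxyls are silylated (TBSCl, imidazole, DMF) to give (1S,4S)-1,4-bis[4-(benzyloxy)-3-methoxyphenyl]-1,4-bis[(tert-butyldimethylsilyl)oxy]-2,3-dimethylidenebutane F1. Bromine (1 equiv, CH2Cl2, −78 °C to 0 °C) should add in the 1,4-sense, as it does with 2,3-disubstituted buta-1,3-dienes, to give (1S,4S,2E)-1,4-bis[4-(benzyloxy)-3-methoxyphenyl]-2,3-bis(bromomethyl)-1,4-bis[(tert-butyldimethylsilyl)oxy]but-2-ene F2, with the two bulky carbinol arms trans. Bu4NF in THF then removes both silyl groups, and the liberated alkoxides close both rings by 5-exo-tet Williamson substitution at the allylic CH2Br groups to give 10.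

2. Step 6. The risks are slow addition of borane to the tetrasubstituted, inductively deactivated alkene and β-alkoxy elimination of the organoborane with opening of a ring. The fallback sets out from 10 and comes back at 12. Epoxidation with dimethyldioxirane (acetone, 0 °C) on the face opposite the aryl groups gives (1S,3aS,4S,6aS)-1,4-bis[4-(benzyloxy)-3-methoxyphenyl]-3a,6a-epoxytetrahydro-1H,3H-furo[3,4-c]furan F3, with the oxirane oxygen anti to both aryl groups. Cp2TiCl (from Cp2TiCl2 and Zn) with 1,4-cyclohexadiene in THF should open one of the two equivalent C–O bonds homolytically (titanocene-mediated reductive epoxide opening), and hydrogen-atom transfer to the tertiary bridgehead radical can only give the cis-fused alcohol 12.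

3. Step 3. The risks are poor discrimination between the aryl and alkynyl flanks of the ketone (low enantioselectivity and much meso diol) and reduction of the electron-poor triple bond. The fallback sets out from 1 and comes back at 6, bypassing 4 and 5. Asymmetric alkynylation of 1 with trimethylsilylacetylene (ZnMe2, ProPhenol ligand of the enantiomeric series that gives the S carbinol, toluene) gives (S)-1-[4-(benzyloxy)-3-methoxyphenyl]-3-(trimethylsilyl)prop-2-yn-1-ol F4. K2CO3 in MeOH removes the silyl group to give (R)-1-[4-(benzyloxy)-3-methoxyphenyl]prop-2-yn-1-ol F5 (same spatial arrangement; the descriptor changes only through the priority rules). The dianion of F5 (n-BuLi, 2 equiv, THF, −78 °C) is added to a second molecule of 1 without stereocontrol, and chromatographic removal of the meso diol leaves 6, whose enantiomeric purity should match that of F5 because the carbinol centre made in the alkynylation is carried through unchanged.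

Further compounds
F1 | step 5 | (1S,4S)-1,4-bis[4-(benzyloxy)-3-methoxyphenyl]-1,4-bis[(tert-butyldimethylsilyl)oxy]-2,3-dimethylidenebutane | CC(C)(C)[Si](C)(C)O[C@H](C(=C)C(=C)[C@@H](O[Si](C)(C)C(C)(C)C)c1ccc(OCc2ccccc2)c(OC)c1)c1ccc(OCc2ccccc2)c(OC)c1
F2 | step 5 | (1S,4S,2E)-1,4-bis[4-(benzyloxy)-3-methoxyphenyl]-2,3-bis(bromomethyl)-1,4-bis[(tert-butyldimethylsilyl)oxy]but-2-ene | BrC/C([C@@H](O[Si](C)(C)C(C)(C)C)c1ccc(OCc2ccccc2)c(OC)c1)=C(/CBr)[C@@H](O[Si](C)(C)C(C)(C)C)c1ccc(OCc2ccccc2)c(OC)c1
F3 | step 6 | (1S,3aS,4S,6aS)-1,4-bis[4-(benzyloxy)-3-methoxyphenyl]-3a,6a-epoxytetrahydro-1H,3H-furo[3,4-c]furan, oxirane oxygen anti to both aryl groups | COc1cc([C@@H]2OC[C@@]3(O4)[C@]24CO[C@H]3c2ccc(OCc5ccccc5)c(OC)c2)ccc1OCc1ccccc1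
F4 | step 3 | (S)-1-[4-(benzyloxy)-3-methoxyphenyl]-3-(trimethylsilyl)prop-2-yn-1-ol | C[Si](C)(C)C#C[C@@H](O)c1ccc(OCc2ccccc2)c(OC)c1
F5 | step 3 | (R)-1-[4-(benzyloxy)-3-methoxyphenyl]prop-2-yn-1-ol | C#C[C@@H](O)c1ccc(OCc2ccccc2)c(OC)c1
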